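The target is the trans-(3S,4R)-isoflavan-4-ol. The retrosynthesis removes the O-protecting groups, cuts O1–C2 of ring C, then cuts C5–C6, C4a–C8a and C8–C8a of ring A together, and finally cuts C3–C4 and C1'–C3.
Enabling feature: across ring A, C6–OMe lies para to C8a–O1. C7 and C8 on one flank are methoxylated, and the other flank holds C5–H and the chain-bearing C4a.
An alkenyl(methoxy)carbene chromium complex, one CO ligand and a terminal alkyne assemble exactly this 4-methoxyphenol, and O1 emerges as the only free hydroxyl.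
Forward order: ring B is bought as a quinone and becomes an arylacetyl imide. An aldol joins C3 to C4 and brings in the alkyne, ring A is built on that alkyne, and ring C closes last through O1–C2.
Stereochemistry: one Evans syn aldol with the (R)-4-benzyloxazolidinone sets C3 and C4 together. The syn open chain becomes the trans ring C, and no later step touches either centre.

Key step: step 13

Assumption: chroman numbering (O1, C2, C3, C4, C4a, C5–C8, C8a; primed atoms for ring B) is used for these atoms in open-chain precursors too, and the quinone and the zinc reagent (as a THF solution) are taken as purchasable.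

Step 1
Reactants: 1 2,3-dimethoxy-1,4-benzoquinone
Product: 3 1,4-bis(benzyloxy)-2,3-dimethoxybenzene, via hydroquinone 2 (not isolated)
Conditions: Na2S2O4, Bu4NBr (cat.), THF/H2O, rt; then aq KOH, BnBr, rt, argon
Reagents that add atoms: benzyl bromide, BrCc1ccccc1
Why: One-pot reductive alkylation of a quinone: Na2S2O4 reduces the quinone before any base is present, and a phase-transfer Williamson etherification then caps both phenoxides while excess reductant keeps the air-sensitive diol from reoxidising.

Step 2
Reactants: 3 1,4-bis(benzyloxy)-2,3-dimethoxybenzene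
Product: 4 2,5-bis(benzyloxy)-1-bromo-3,4-dimethoxybenzene
Conditions: NBS (1.0 equiv), MeCN, 0 °C to rt, dark
Reagents that add atoms: N-bromosuccinimide, O=C1CCC(=O)N1Br
Why: Electrophilic aromatic bromination: the two open ring positions are equivalent by symmetry and far more activated than the benzyl rings, and the first bromine slows a second substitution.

Step 3
Reactants: 4 2,5-bis(benzyloxy)-1-bromo-3,4-dimethoxybenzene; 5 (2-ethoxy-2-oxoethyl)zinc bromide
Product: 6 ethyl 2-[2,5-bis(benzyloxy)-3,4-dimethoxyphenyl]acetate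
Conditions: Pd2(dba)3 (2 mol%), XPhos (8 mol%), THF, 60 °C
Reagents that add atoms: none
Why: Negishi-type cross-coupling of a Reformatsky reagent with an aryl bromide forms C1'–C3; the bulky electron-rich biarylphosphine helps zerovalent palladium insert into the electron-rich, ortho-substituted C–Br bond, and the weakly basic zinc enolate tolerates all the ethers.

Step 4
Reactants: 6 ethyl 2-[2,5-bis(benzyloxy)-3,4-dimethoxyphenyl]acetate
Product: 7 2-[2,5-bis(benzyloxy)-3,4-dimethoxyphenyl]acetic acid
Conditions: LiOH, THF/EtOH/H2O, rt; then 1 M HCl to pH 3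
Reagents that add atoms: lithium hydroxide, [Li+].[OH-]
Why: Ester saponification, to which the aryl ethers are inert.

Step 5
Reactants: 7 2-[2,5-bis(benzyloxy)-3,4-dimethoxyphenyl]acetic acid; 8 (R)-4-benzyloxazolidin-2-one
Product: 10 (R)-4-benzyl-3-{2-[2,5-bis(benzyloxy)-3,4-dimethoxyphenyl]acetyl}oxazolidin-2-one, via mixed pivalic anhydride 9 (not isolated)
Conditions: PivCl, Et3N, THF, −20 °C; then LiCl, 8, −20 °C to rt
Reagents that add atoms: pivaloyl chloride, CC(C)(C)C(=O)Cl (its acyl group is found in 9 only)
Why: N-Acylation of an oxazolidinone through a mixed anhydride under LiCl/Et3N activation; the tert-butyl group steers attack to the arylacetyl carbonyl, and no strong base is present that could metalate the benzylic positions.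

Step 6
Reactants: 10 (R)-4-benzyl-3-{2-[2,5-bis(benzyloxy)-3,4-dimethoxyphenyl]acetyl}oxazolidin-2-one; 11 3-(trimethylsilyl)propynal
Product: 13 (R)-4-benzyl-3-{(2R,3R)-2-[2,5-bis(benzyloxy)-3,4-dimethoxyphenyl]-3-hydroxy-5-(trimethylsilyl)pent-4-ynoyl}oxazolidin-2-one (syn aldol), via Z-boron enolate 12 (not isolated)
Conditions: Bu2BOTf (1.2 equiv), Et3N (1.4 equiv), CH2Cl2, 0 °C; 11, −78 to 0 °C; pH 7 buffer, MeOH, 30% H2O2, 0 °C
Reagents that add atoms: dibutylboron triflate, CCCCB(CCCC)OS(=O)(=O)C(F)(F)F (its boron unit is found in 12 only)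
Why: Evans syn aldol: soft enolisation gives the Z boron enolate, which meets the ynal in a Zimmerman–Traxler chair on the enolate face away from the benzyl group of the (R)-auxiliary, so C3 and C4 are set together as the (2R,3R)-syn pair that corresponds to the trans (3S,4R) relationship once the chain ends are tied into ring C.

Step 7
Reactants: 13 syn aldol
Product: 14 (R)-4-benzyl-3-{(2R,3R)-2-[2,5-bis(benzyloxy)-3,4-dimethoxyphenyl]-3-(tert-butyldimethylsilyloxy)-5-(trimethylsilyl)pent-4-ynoyl}oxazolidin-2-one
Conditions: TBSOTf, 2,6-lutidine, CH2Cl2, 0 °C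
Reagents that add atoms: tert-butyldimethylsilyl triflate, CC(C)(C)[Si](C)(C)OS(=O)(=O)C(F)(F)F
Why: O-Silylation of a hindered secondary alcohol with a silyl triflate and a non-nucleophilic base, fast enough at low temperature to outrun retro-aldol cleavage and epimerisation at the acidic C3–H.

Step 8
Reactants: 14 silylated aldol imide
Product: 15 (2S,3R)-2-[2,5-bis(benzyloxy)-3,4-dimethoxyphenyl]-3-(tert-butyldimethylsilyloxy)-5-(trimethylsilyl)pent-4-yn-1-ol
Conditions: LiBH4, H2O (1 equiv), Et2O, 0 °C
Reagents that add atoms: none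
Why: Reductive removal of the Evans auxiliary with water-activated LiBH4, which favours attack at the exocyclic carbonyl of hindered imides and turns it into the C2 hydroxymethyl group; the auxiliary is recovered, and C3 (descriptor changes to S by priority only) is no longer enolisable.

Step 9
Reactants: 15 primary alcohol
Product: 16 [(3R,4R)-4-[2,5-bis(benzyloxy)-3,4-dimethoxyphenyl]-3-(tert-butyldimethylsilyloxy)-5-chloropent-1-yn-1-yl]trimethylsilane
Conditions: PPh3, CCl4, CH2Cl2, 0 °C to rt
Reagents that add atoms: tetrachloromethane, ClC(Cl)(Cl)Cl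
Why: Appel chlorination: the primary alcohol is activated as an alkoxyphosphonium ion and displaced by chloride in an SN2 step at the non-stereogenic C2, under near-neutral conditions that spare both silyl groups.

Step 10
Reactants: 16 silylalkyne chloride
Product: 17 (3R,4R)-4-[2,5-bis(benzyloxy)-3,4-dimethoxyphenyl]-3-(tert-butyldimethylsilyloxy)-5-chloropent-1-yne
Conditions: K2CO3 (0.2 equiv), MeOH/THF, 0 °C to rt
Reagents that add atoms: none
Why: Base-catalysed methanolysis of the alkynyl C–Si bond, selective because the bulky silyl ether and the primary chloride do not react at this temperature; it is placed after the chlorination so that no free primary hydroxyl can invite silyl migration.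

Step 11
Reactants: 18 1,1,2-trimethoxyethane
Product: 19 (Z)-1,2-dimethoxyethene
Conditions: TMSOTf (1.1 equiv), i-Pr2NEt (1.2 equiv), CH2Cl2, −20 °C to rt; fractional distillation
Reagents that add atoms: none
Why: Silyl-triflate-mediated elimination of methanol from an acetal (ionisation to the oxocarbenium ion, then removal of a C2 proton by the hindered amine); the Z alkene is the thermodynamically preferred 1,2-dialkoxyethene and is taken by distillation, and any E isomer carried along would end in the same arene because the alkene geometry is erased when ring A aromatises.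

Step 12
Reactants: 19 (Z)-1,2-dimethoxyethene; 20 chromium hexacarbonyl
Product: 23 pentacarbonyl[(Z)-1,2-dimethoxyvinyl(methoxy)carbene]chromium, via vinyllithium 21 (not isolated), via lithium acylpentacarbonylchromate 22 (not isolated)
Conditions: t-BuLi (1.05 equiv), THF, −78 to −40 °C; Cr(CO)6, −78 °C to rt; solvent removed; Me3OBF4, CH2Cl2, 0 °C; argon throughout
Reagents that add atoms: trimethyloxonium tetrafluoroborate, C[O+](C)C.F[B-](F)(F)F; tert-butyllithium, [Li]C(C)(C)C (its lithium is found in 21 and 22 only)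
Why: Fischer route to alkoxycarbene complexes: the oxygen-acidified vinylic C–H is lithiated with retention of geometry (as for methyl vinyl ether and for 2,3-dihydro-1,4-dioxine, the cyclic Z-1,2-dialkoxyethene), the vinyllithium adds to a CO ligand, and the hard oxonium salt methylates the acylate oxygen, which leaves the β-methoxy group trans to the carbene carbon.

Step 13
Reactants: 17 (3R,4R)-4-[2,5-bis(benzyloxy)-3,4-dimethoxyphenyl]-3-(tert-butyldimethylsilyloxy)-5-chloropent-1-yne; 23 pentacarbonyl[(Z)-1,2-dimethoxyvinyl(methoxy)carbene]chromium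
Product: 25 6-{(1R,2R)-2-[2,5-bis(benzyloxy)-3,4-dimethoxyphenyl]-1-(tert-butyldimethylsilyloxy)-3-chloropropyl}-2,3,4-trimethoxyphenol, via arene-Cr(CO)3 complex 24 (not isolated)
Conditions: 23 (1.5 equiv), THF (degassed, 0.1 M), 55 °C, argon; then air, Et2O, rt, daylight
Reagents that add atoms: none
Why: Thermal loss of one CO from 23 opens a site for the alkyne, which inserts into the Cr=C bond so that its CH carbon bonds to the carbene carbon (C5–C6) and its substituted carbon becomes the new chromium-bound centre, where CO migration (C4a–C8a) gives a chromium-held dienylketene. Ring A then closes by a six-electron electrocyclisation joining the ketene carbon C8a to the methoxy-bearing vinyl terminus C8, and enolisation of the cyclohexadienone gives the phenol as its Cr(CO)3 complex 24, from which brief exposure to air removes the metal. This is the Dötz benzannulation, a formal [3+2+1] cycloaddition documented for alkenyl(alkoxy)carbene chromium complexes, α-alkoxyvinyl ones included, and for terminal alkynes carrying propargylic silyl ethers. The selectivity needed is regiochemical, and the contrast between the branched propargylic carbon C4 and hydrogen keeps the large group away from the carbene methoxy group during insertion, so C4a ends up next to the C8a hydroxyl and C5–H next to C6. Preference for the phenol over five-membered products rests on the alkenyl rather than aryl nature of the complex, on the coordinating solvent, on methoxy being a much weaker donor than the amino groups known to suppress CO insertion, and on the absence of any protic group that could trap the ketene. No stereocentre is formed, the planar chirality of 24 disappears on demetalation, and C3 and C4 are spectators under these neutral conditions.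

Step 14
Reactants: 25 open-chain chlorophenol
Product: 26 (3S,4R)-3-[2,5-bis(benzyloxy)-3,4-dimethoxyphenyl]-4-(tert-butyldimethylsilyloxy)-6,7,8-trimethoxychroman
Conditions: K2CO3 (2 equiv), DMF, 60 °C, argon
Reagents that add atoms: none
Why: Intramolecular Williamson etherification (6-exo-tet) closes ring C: O1 is the only acidic hydroxyl, its phenoxide can reach the chloride through a six-membered transition state, and substitution at the non-stereogenic C2 leaves C3 and C4 untouched, the syn chain folding into the trans ring with both substituents pseudoequatorial.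

Step 15
Reactants: 26 protected chroman
Product: 27 2,3-dimethoxy-5-[(3S,4R)-4-(tert-butyldimethylsilyloxy)-6,7,8-trimethoxychroman-3-yl]benzene-1,4-diol
Conditions: H2 (1 atm), Pd/C (10 wt%), EtOAc, rt; filtration under argon
Reagents that add atoms: none
Why: Catalytic hydrogenolysis of aryl benzyl ethers; it is run while C4–O still carries the bulky silyl group and in a neutral aprotic solvent, so the donor-activated benzylic C4–O bond should be shielded from reductive cleavage.

Step 16
Reactants: 27 silyl-protected hydroquinone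
Product: 28 (3S,4R)-3-(2,5-dihydroxy-3,4-dimethoxyphenyl)-6,7,8-trimethoxychroman-4-ol (target)
Conditions: TBAF/AcOH (1:1), THF (degassed), 0 °C to rt, argon
Reagents that add atoms: none
Why: Fluoride-induced cleavage of the Si–O bond, which retains the C4 configuration because the C4–O bond is never broken; the acetic acid buffer keeps the hydroquinone protonated against autoxidation, yet the medium is too weakly acidic to ionise C4 toward ring closure with the 2'-hydroxyl.

Compound list
1 | 2,3-dimethoxy-1,4-benzoquinone | COC1=C(OC)C(=O)C=CC1=O | starting material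
2 | 2,3-dimethoxybenzene-1,4-diol | COc1c(O)ccc(O)c1OC | intermediate
3 | 1,4-bis(benzyloxy)-2,3-dimethoxybenzene | COc1c(OCc2ccccc2)ccc(OCc2ccccc2)c1OC | intermediate
4 | 2,5-bis(benzyloxy)-1-bromo-3,4-dimethoxybenzene | COc1c(OCc2ccccc2)cc(Br)c(OCc2ccccc2)c1OC | intermediate
5 | (2-ethoxy-2-oxoethyl)zinc bromide | CCOC(=O)C[Zn]Br | starting material
6 | ethyl 2-[2,5-bis(benzyloxy)-3,4-dimethoxyphenyl]acetate | CCOC(=O)Cc1cc(OCc2ccccc2)c(OC)c(OC)c1OCc1ccccc1 | intermediate
7 | 2-[2,5-bis(benzyloxy)-3,4-dimethoxyphenyl]acetic acid | OC(=O)Cc1cc(OCc2ccccc2)c(OC)c(OC)c1OCc1ccccc1 | intermediate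
8 | (R)-4-benzyloxazolidin-2-one | O=C1N[C@H](Cc2ccccc2)CO1 | starting material
9 | 2-[2,5-bis(benzyloxy)-3,4-dimethoxyphenyl]acetic pivalic anhydride | CC(C)(C)C(=O)OC(=O)Cc1cc(OCc2ccccc2)c(OC)c(OC)c1OCc1ccccc1 | intermediate
10 | (R)-4-benzyl-3-{2-[2,5-bis(benzyloxy)-3,4-dimethoxyphenyl]acetyl}oxazolidin-2-one | O=C(Cc1cc(OCc2ccccc2)c(OC)c(OC)c1OCc1ccccc1)N1C(=O)OC[C@H]1Cc1ccccc1 | intermediate
11 | 3-(trimethylsilyl)propynal | C[Si](C)(C)C#CC=O | starting material
12 | (Z)-dibutylboron enolate of imide 10 | CCCCB(CCCC)O/C(=C\c1cc(OCc2ccccc2)c(OC)c(OC)c1OCc1ccccc1)N1C(=O)OC[C@H]1Cc1ccccc1 | intermediate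
13 | (R)-4-benzyl-3-{(2R,3R)-2-[2,5-bis(benzyloxy)-3,4-dimethoxyphenyl]-3-hydroxy-5-(trimethylsilyl)pent-4-ynoyl}oxazolidin-2-one | O=C(N1C(=O)OC[C@H]1Cc1ccccc1)[C@H](c1cc(OCc2ccccc2)c(OC)c(OC)c1OCc1ccccc1)[C@@H](O)C#C[Si](C)(C)C | intermediate
14 | (R)-4-benzyl-3-{(2R,3R)-2-[2,5-bis(benzyloxy)-3,4-dimethoxyphenyl]-3-(tert-butyldimethylsilyloxy)-5-(trimethylsilyl)pent-4-ynoyl}oxazolidin-2-one | O=C(N1C(=O)OC[C@H]1Cc1ccccc1)[C@H](c1cc(OCc2ccccc2)c(OC)c(OC)c1OCc1ccccc1)[C@@H](O[Si](C)(C)C(C)(C)C)C#C[Si](C)(C)C | intermediate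
15 | (2S,3R)-2-[2,5-bis(benzyloxy)-3,4-dimethoxyphenyl]-3-(tert-butyldimethylsilyloxy)-5-(trimethylsilyl)pent-4-yn-1-ol | OC[C@H](c1cc(OCc2ccccc2)c(OC)c(OC)c1OCc1ccccc1)[C@@H](O[Si](C)(C)C(C)(C)C)C#C[Si](C)(C)C | intermediate
16 | [(3R,4R)-4-[2,5-bis(benzyloxy)-3,4-dimethoxyphenyl]-3-(tert-butyldimethylsilyloxy)-5-chloropent-1-yn-1-yl]trimethylsilane | ClC[C@H](c1cc(OCc2ccccc2)c(OC)c(OC)c1OCc1ccccc1)[C@@H](O[Si](C)(C)C(C)(C)C)C#C[Si](C)(C)C | intermediate
17 | (3R,4R)-4-[2,5-bis(benzyloxy)-3,4-dimethoxyphenyl]-3-(tert-butyldimethylsilyloxy)-5-chloropent-1-yne | ClC[C@H](c1cc(OCc2ccccc2)c(OC)c(OC)c1OCc1ccccc1)[C@@H](O[Si](C)(C)C(C)(C)C)C#C | intermediate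
18 | 1,1,2-trimethoxyethane | COCC(OC)OC | starting material
19 | (Z)-1,2-dimethoxyethene | CO/C=C\OC | intermediate
20 | chromium hexacarbonyl | O=C=[Cr](=C=O)(=C=O)(=C=O)(=C=O)=C=O | starting material
21 | (Z)-1,2-dimethoxyvinyllithium | CO/C=C(\OC)[Li] | intermediate
22 | lithium pentacarbonyl[(Z)-2,3-dimethoxy-1-oxidoprop-2-enylidene]chromate | CO/C=C(\OC)C([O-])=[Cr](=C=O)(=C=O)(=C=O)(=C=O)=C=O.[Li+] | intermediate
23 | pentacarbonyl[(Z)-1,2-dimethoxyvinyl(methoxy)carbene]chromium | CO/C=C(\OC)C(OC)=[Cr](=C=O)(=C=O)(=C=O)(=C=O)=C=O | intermediate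
24 | tricarbonyl(η6-arene)chromium complex of phenol 25, metal on ring A (written as two components) | ClC[C@H](c1cc(OCc2ccccc2)c(OC)c(OC)c1OCc1ccccc1)[C@H](c1cc(OC)c(OC)c(OC)c1O)O[Si](C)(C)C(C)(C)C.O=C=[Cr](=C=O)=C=O | intermediate
25 | 6-{(1R,2R)-2-[2,5-bis(benzyloxy)-3,4-dimethoxyphenyl]-1-(tert-butyldimethylsilyloxy)-3-chloropropyl}-2,3,4-trimethoxyphenol | ClC[C@H](c1cc(OCc2ccccc2)c(OC)c(OC)c1OCc1ccccc1)[C@H](c1cc(OC)c(OC)c(OC)c1O)O[Si](C)(C)C(C)(C)C | intermediate
26 | (3S,4R)-3-[2,5-bis(benzyloxy)-3,4-dimethoxyphenyl]-4-(tert-butyldimethylsilyloxy)-6,7,8-trimethoxychroman | COc1cc2c(c(OC)c1OC)OC[C@H](c1cc(OCc3ccccc3)c(OC)c(OC)c1OCc1ccccc1)[C@H]2O[Si](C)(C)C(C)(C)C | intermediate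
27 | 2,3-dimethoxy-5-[(3S,4R)-4-(tert-butyldimethylsilyloxy)-6,7,8-trimethoxychroman-3-yl]benzene-1,4-diol | COc1cc2c(c(OC)c1OC)OC[C@H](c1cc(O)c(OC)c(OC)c1O)[C@H]2O[Si](C)(C)C(C)(C)C | intermediate
28 | (3S,4R)-3-(2,5-dihydroxy-3,4-dimethoxyphenyl)-6,7,8-trimethoxychroman-4-ol | COc1cc2c(c(OC)c1OC)OC[C@H](c1cc(O)c(OC)c(OC)c1O)[C@H]2O | target

Total step count: 16. Longest linear sequence: 14 (steps 1–10 and 13–16); steps 11 and 12 form the two-step side branch.

Steps most likely to fail

Step 13.
- **Risk:** The β-methoxy group pushes electron density through the vinyl unit onto chromium and strengthens the Cr–CO bonds. CO loss may then be slow compared with thermal decay of the complex. After alkyne insertion, CO migration may be skipped, which would divert the reaction to five-membered ring closure.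
- **Fallback:** Ring A is still written from open-chain parts on the same alkyne, but through a Moore rearrangement. It sets out from 17 and rejoins the route at 26. Alkyne 17 is deprotonated with n-BuLi (THF, −78 °C) to the lithium acetylide F1. This adds to one carbonyl of commercial dimethyl squarate and, after an NH4Cl quench, gives the 4-alkynyl-4-hydroxy-2,3-dimethoxycyclobutenone F2, whose epimers at the new carbinol carbon are of no consequence. Heating in toluene or p-xylene opens the four-membered ring to an alkynyl vinylketene, which recloses to the 5-substituted 2,3-dimethoxy-1,4-benzoquinone F3. Na2S2O4 reduces this to the hydroquinone F4. With K2CO3 in degassed DMF, only the hydroxyl ortho to the side chain can reach C2, so O1–C2 closes to the 6-hydroxychroman F5. MeI added to the same flask methylates the remaining C6 hydroxyl and gives 26.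

Step 12.
- **Risk:** In the vinyllithium, lithium and the β-methoxy group are anti. β-Elimination of lithium methoxide may therefore compete if deprotonation is slow enough to require warming.
- **Fallback:** No vinyl anion is needed. The fallback sets out from 19 and 20 and rejoins the route at 23. Enol ether 19 is C-acylated with oxalyl chloride (0 °C to rt) to (Z)-3,4-dimethoxy-2-oxobut-3-enoyl chloride F6. Heating to about 120 °C expels CO and leaves (Z)-2,3-dimethoxyacryloyl chloride F7, following the established conversion of alkyl vinyl ethers into 3-alkoxyacryloyl chlorides. Separately, 20 is reduced with NaC10H8 (from Na and naphthalene, THF, −78 °C) to disodium pentacarbonylchromate F8. Acylation of this dianion by F7 gives the sodium acylpentacarbonylchromate F9, and Me3OBF4 methylates it on oxygen to 23.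

Step 16.
- **Risk:** Fluoride attack at the hindered secondary benzylic silyl ether may be sluggish in the buffered medium. Over long reaction times the free hydroquinone may autoxidise.
- **Fallback:** The two deprotections are exchanged so that no free hydroquinone ever meets fluoride. The fallback sets out from 26 and rejoins at 28. Unbuffered TBAF (THF, rt) removes the silyl group from 26 to give the bis(benzyl)-protected chroman-4-ol F10. The benzyl ethers are then hydrogenolysed last (H2, Pd/C, EtOAc, rt, stopped at consumption of F10), so the target is obtained by filtration alone.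

Further compounds
F1 | step 13 | lithium acetylide of alkyne 17 | ClC[C@H](c1cc(OCc2ccccc2)c(OC)c(OC)c1OCc1ccccc1)[C@@H](O[Si](C)(C)C(C)(C)C)C#C[Li]
F2 | step 13 | 4-{(3R,4R)-4-[2,5-bis(benzyloxy)-3,4-dimethoxyphenyl]-3-(tert-butyldimethylsilyloxy)-5-chloropent-1-yn-1-yl}-4-hydroxy-2,3-dimethoxycyclobut-2-en-1-one (both C4 epimers) | ClC[C@H](c1cc(OCc2ccccc2)c(OC)c(OC)c1OCc1ccccc1)[C@@H](O[Si](C)(C)C(C)(C)C)C#CC1(O)C(=O)C(OC)=C1OC
F3 | step 13 | 5-{(1R,2R)-2-[2,5-bis(benzyloxy)-3,4-dimethoxyphenyl]-1-(tert-butyldimethylsilyloxy)-3-chloropropyl}-2,3-dimethoxy-1,4-benzoquinone | ClC[C@H](c1cc(OCc2ccccc2)c(OC)c(OC)c1OCc1ccccc1)[C@@H](O[Si](C)(C)C(C)(C)C)C1=CC(=O)C(OC)=C(OC)C1=O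
F4 | step 13 | 5-{(1R,2R)-2-[2,5-bis(benzyloxy)-3,4-dimethoxyphenyl]-1-(tert-butyldimethylsilyloxy)-3-chloropropyl}-2,3-dimethoxybenzene-1,4-diol | ClC[C@H](c1cc(OCc2ccccc2)c(OC)c(OC)c1OCc1ccccc1)[C@@H](O[Si](C)(C)C(C)(C)C)c1cc(O)c(OC)c(OC)c1O
F5 | step 13 | (3S,4R)-3-[2,5-bis(benzyloxy)-3,4-dimethoxyphenyl]-4-(tert-butyldimethylsilyloxy)-7,8-dimethoxychroman-6-ol | COc1c(O)cc2c(c1OC)OC[C@H](c1cc(OCc3ccccc3)c(OC)c(OC)c1OCc1ccccc1)[C@H]2O[Si](C)(C)C(C)(C)C
F6 | step 12 | (Z)-3,4-dimethoxy-2-oxobut-3-enoyl chloride | CO/C=C(\OC)C(=O)C(=O)Cl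
F7 | step 12 | (Z)-2,3-dimethoxyacryloyl chloride | CO/C=C(\OC)C(=O)Cl
F8 | step 12 | disodium pentacarbonylchromate, Na2Cr(CO)5 | [Na+].[Na+].O=C=[Cr-2](=C=O)(=C=O)(=C=O)=C=O
F9 | step 12 | sodium pentacarbonyl[(Z)-2,3-dimethoxy-1-oxidoprop-2-enylidene]chromate | CO/C=C(\OC)C([O-])=[Cr](=C=O)(=C=O)(=C=O)(=C=O)=C=O.[Na+]
F10 | step 16 | (3S,4R)-3-[2,5-bis(benzyloxy)-3,4-dimethoxyphenyl]-6,7,8-trimethoxychroman-4-ol | COc1cc2c(c(OC)c1OC)OC[C@H](c1cc(OCc3ccccc3)c(OC)c(OC)c1OCc1ccccc1)[C@H]2O
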